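**Assumption:** the SMILES contains no stereocentre and gives no descriptor for the C5–C5' axis. The compound is therefore made as drawn, with the axis uncontrolled (racemic if the axis proves configurationally stable).

Unit A is the 6-hydroxychromone half. Unit B is the 8-hydroxychromone half.

## Retrosynthetic overview
1. Target ⇒ open tetramethoxy biaryl bis(ynone). This breaks the two pyranone C–O bonds (O1–C2 and O1'–C2') and masks the four O–H groups as O–Me.
2. Bis(ynone) ⇒ biaryl-2,2'-dicarbaldehyde + 2 × 4-phenyl-1-butyne (two-directional alkynylation/oxidation).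
3. Dicarbaldehyde ⇒ 6-bromo-2,3-dimethoxybenzaldehyde + 2-bromo-3,6-dimethoxybenzaldehyde (borylation/Suzuki coupling, which sets C5–C5' early).
4. Bromoaldehydes ⇒ 2,3-dimethoxybenzaldehyde (bromination) and 2-bromo-1,4-dimethoxybenzene (lithiation/formylation).
5. Ring order: both benzene rings are bought. The pyranone rings of unit A and unit B are closed together in the last step.

## Route

Step 1
Reactants: 1 2,3-dimethoxybenzaldehyde
Product: 2 6-bromo-2,3-dimethoxybenzaldehyde
Conditions: NBS (1.1 equiv), DMF, rt, 48 h
Reagents that add atoms: N-bromosuccinimide, O=C1CCC(=O)N1Br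
Why: Electrophilic aromatic bromination: the 2-methoxy group is pushed out of the ring plane by its two neighbours and donates little, so the coplanar 3-methoxy group steers bromine to its para position C6, which is the known outcome with NBS in DMF; no stereocentre is formed.

Step 2
Reactants: 3 2-bromo-1,4-dimethoxybenzene
Product: 5 2-bromo-3,6-dimethoxybenzaldehyde, via (2-bromo-3,6-dimethoxyphenyl)lithium 4 (not isolated)
Conditions: LiN(iPr)2 (LDA, commercial solution, 1.1 equiv), THF, −78 °C, 1 h; DMF (1.5 equiv), −78 to 0 °C; 1 M HCl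
Reagents that add atoms: N,N-dimethylformamide, CN(C)C=O
Why: Directed ortho-metalation followed by formylation with DMF: the C–H flanked by Br and OMe is by far the most acidic, the amide base deprotonates without bromine–lithium exchange, and at −78 °C aryllithium 4 is trapped before it can lose LiBr to an aryne.

Step 3
Reactants: 2 6-bromo-2,3-dimethoxybenzaldehyde, 5 2-bromo-3,6-dimethoxybenzaldehyde
Product: 7 3,3',4',6-tetramethoxybiphenyl-2,2'-dicarbaldehyde, via pinacol boronate 6 (not isolated)
Conditions: 2, B2pin2 (1.1 equiv), Pd(OAc)2 (3 mol %), SPhos (6 mol %), KOAc (2 equiv), dioxane, 90 °C; then 5 (0.95 equiv), aq K3PO4 (3 equiv), 90 °C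
Reagents that add atoms: bis(pinacolato)diboron, CC1(C)OB(OC1(C)C)B1OC(C)(C)C(C)(C)O1 (its boryl group stands in 6 only and is lost again in 7)
Why: Miyaura borylation and Suzuki–Miyaura coupling in one flask: the less hindered bromide 2 is borylated, then SPhos-ligated zerovalent palladium inserts into the aldehyde-activated, di-ortho-substituted bromide 5 and joins the rings at the future C5 and C5'; the new axis forms without control.

Step 4
Reactants: 7 3,3',4',6-tetramethoxybiphenyl-2,2'-dicarbaldehyde, 8 4-phenyl-1-butyne (2.1 equiv)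
Product: 11 1,1'-(3,3',4',6-tetramethoxybiphenyl-2,2'-diyl)bis(5-phenylpent-2-yn-1-one), via lithium acetylide 9 (not isolated), via dilithium bis-alkoxide 10 (not isolated)
Conditions: 8, n-BuLi (2.1 equiv), THF, −78 °C; 7, −78 to 0 °C; PhS(Cl)=NtBu (2.3 equiv), −78 °C to rt
Reagents that add atoms: none
Why: Two-directional 1,2-addition of a lithium acetylide to both aldehydes, followed in the same flask by Mukaiyama oxidation of the lithium alkoxides (O–S bond formation, then intramolecular proton abstraction by the imido nitrogen), so the two carbinol stereocentres of 10 are erased at once and no enolisable stage is passed.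

Step 5
Reactants: 11 1,1'-(3,3',4',6-tetramethoxybiphenyl-2,2'-diyl)bis(5-phenylpent-2-yn-1-one)
Product: 13 6,8'-dihydroxy-2,2'-bis(2-phenylethyl)-[5,5'-bi-4H-chromene]-4,4'-dione (target), via 6,8'-dimethoxy-5,5'-bichromone 12 (not isolated)
Conditions: BBr3 (8 equiv), CH2Cl2, −78 to 0 °C, 3 h (ring closures); rt, 12 h (remote ethers); H2O, 0 °C to rt
Reagents that add atoms: none
Why: Proposed new method: a BBr3-triggered demethylative double 6-endo-dig oxa-cyclisation in which each ortho-methoxy oxygen becomes the ring oxygen O1: BBr3 binds the ynone carbonyl, which makes the alkyne β-carbon (future C2) the electrophilic site right next to the flanking OMe group; either the ether oxygen adds directly to give a methyloxonium ion that bromide demethylates (MeBr), or chelation-assisted O–Me cleavage comes first and the aryl-O–BBr2 group displaces bromide from the β-bromo-enone formed by bromide addition, and both paths end in the same O1–C2 bond, with C3 taking its hydrogen from HBr or the water quench; because ethers ortho to a carbonyl group fall much faster than isolated ones, both rings close (12) before the C6 and C8' ethers are cleaved at rt, which keeps the O6 phenol from adding to the neighbouring ketone; 5-exo closure is disfavoured because carbonyl activation places the positive charge on the β-carbon; the closest known reaction types are the iodine monochloride-induced cyclisation of 2-methoxyaryl ynones to 3-iodochromones, the BCl3-induced demethylative oxyboration of 2-alkynylanisoles and plain BBr3 ether cleavage, none of which has been run proton-terminated, twofold on a tri-ortho-substituted biaryl, or merged with global deprotection; no stereocentre is formed and the axis stays uncontrolled.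

## Compound list
1 | 2,3-dimethoxybenzaldehyde | COc1cccc(C=O)c1OC | starting material
2 | 6-bromo-2,3-dimethoxybenzaldehyde | COc1ccc(Br)c(C=O)c1OC | intermediate
3 | 2-bromo-1,4-dimethoxybenzene | COc1ccc(OC)c(Br)c1 | starting material
4 | (2-bromo-3,6-dimethoxyphenyl)lithium | COc1ccc(OC)c(Br)c1[Li] | intermediate
5 | 2-bromo-3,6-dimethoxybenzaldehyde | COc1ccc(OC)c(Br)c1C=O | intermediate
6 | 2,3-dimethoxy-6-(4,4,5,5-tetramethyl-1,3,2-dioxaborolan-2-yl)benzaldehyde | COc1ccc(B2OC(C)(C)C(C)(C)O2)c(C=O)c1OC | intermediate
7 | 3,3',4',6-tetramethoxybiphenyl-2,2'-dicarbaldehyde | COc1ccc(OC)c(-c2ccc(OC)c(OC)c2C=O)c1C=O | intermediate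
8 | 4-phenyl-1-butyne | C#CCCc1ccccc1 | starting material
9 | (4-phenylbut-1-yn-1-yl)lithium | [Li]C#CCCc1ccccc1 | intermediate
10 | dilithium bis(propargylic alkoxide) of the twofold adduct (diastereomer mixture) | COc1ccc(OC)c(-c2ccc(OC)c(OC)c2C(O[Li])C#CCCc2ccccc2)c1C(O[Li])C#CCCc1ccccc1 | intermediate
11 | 1,1'-(3,3',4',6-tetramethoxybiphenyl-2,2'-diyl)bis(5-phenylpent-2-yn-1-one) | COc1ccc(OC)c(-c2ccc(OC)c(OC)c2C(=O)C#CCCc2ccccc2)c1C(=O)C#CCCc1ccccc1 | intermediate
12 | 6,8'-dimethoxy-2,2'-bis(2-phenylethyl)-[5,5'-bi-4H-chromene]-4,4'-dione | O=c1cc(CCc2ccccc2)oc2ccc(OC)c(-c3ccc(OC)c4oc(CCc5ccccc5)cc(=O)c34)c12 | intermediate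
13 | 6,8'-dihydroxy-2,2'-bis(2-phenylethyl)-[5,5'-bi-4H-chromene]-4,4'-dione | O=c1cc(CCc2ccccc2)oc2ccc(O)c(-c3ccc(O)c4oc(CCc5ccccc5)cc(=O)c34)c12 | target

## Step count
Total step count: 5. Longest linear sequence: 4 (1 → 2 → 7 → 11 → 13, or 3 → 5 → 7 → 11 → 13).

## Three steps most likely to fail

**Step 5 (the proposed new step).**
- Risks: bromide addition may fail to lead on to ring closure. The pendant phenyl ring may attack the activated alkyne (hydroarylation to an indane). Some 5-exo closure may occur.
- Fallback, known chemistry only, sets out from 11 and comes back at 12.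
- Iodine monochloride (2.4 equiv, CH2Cl2, −78 °C to rt) effects the established iodocyclisation of 2-methoxyaryl ynones. It gives 3,3'-diiodo-6,8'-dimethoxy-2,2'-bis(2-phenylethyl)-5,5'-bichromone F1.
- Formate hydrodeiodination (Pd(PPh3)4, HCO2Na, DMF, 80 °C) gives 12, now isolated.
- Ordinary BBr3 cleavage of the two remaining aryl methyl ethers takes 12 to 13.

**Step 3.**
- Risks: protodeboronation of the ortho-formyl boronate 6, slow coupling at the di-ortho-substituted bromide, and a Cannizzaro-type reaction of the dialdehyde in hot aqueous base.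
- Fallback sets out from 2 and 5 and comes back at 7. It is a water- and base-free Negishi coupling.
- 2 is converted with HC(OMe)3 and catalytic TsOH in MeOH into 1-bromo-2-(dimethoxymethyl)-3,4-dimethoxybenzene F2.
- Bromine–lithium exchange (n-BuLi, THF, −78 °C) gives [2-(dimethoxymethyl)-3,4-dimethoxyphenyl]lithium F3.
- ZnCl2 gives [2-(dimethoxymethyl)-3,4-dimethoxyphenyl]zinc chloride F4.
- Coupling with 5 (Pd(OAc)2, SPhos, THF, 50 °C; the free aldehyde of 5 tolerates the arylzinc) gives 2'-(dimethoxymethyl)-3,3',4',6-tetramethoxybiphenyl-2-carbaldehyde F5.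
- 1 M HCl in the work-up frees 7.

**Step 4.**
- Risks: after the first addition the alkoxide can close onto the second aldehyde to give a seven-membered lactol alkoxide, which would then be oxidised to a lactone. Surplus acetylide can also attack the ynone as it forms.
- Fallback sets out from 7 and comes back at 13. It replaces the ynone by the classical 1,3-diketone.
- 4-Phenylbutan-2-one (commercial) and LiN(iPr)2 (THF, −78 °C) give lithium 4-phenylbut-1-en-2-olate F6.
- F6 adds to both aldehydes to give 1,1'-(3,3',4',6-tetramethoxybiphenyl-2,2'-diyl)bis(1-hydroxy-5-phenylpentan-3-one) F7.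
- Dess–Martin periodinane gives 1,1'-(3,3',4',6-tetramethoxybiphenyl-2,2'-diyl)bis(5-phenylpentane-1,3-dione) F8.
- Refluxing 48 % HBr/AcOH effects the known demethylative cyclodehydration to 13.

## Further compounds
F1 | step 5 | 3,3'-diiodo-6,8'-dimethoxy-2,2'-bis(2-phenylethyl)-5,5'-bichromone | O=c1c(I)c(CCc2ccccc2)oc2ccc(OC)c(-c3ccc(OC)c4oc(CCc5ccccc5)c(I)c(=O)c34)c12
F2 | step 3 | 1-bromo-2-(dimethoxymethyl)-3,4-dimethoxybenzene | COc1ccc(Br)c(C(OC)OC)c1OC
F3 | step 3 | [2-(dimethoxymethyl)-3,4-dimethoxyphenyl]lithium | COc1ccc([Li])c(C(OC)OC)c1OC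
F4 | step 3 | [2-(dimethoxymethyl)-3,4-dimethoxyphenyl]zinc chloride | COc1ccc([Zn]Cl)c(C(OC)OC)c1OC
F5 | step 3 | 2'-(dimethoxymethyl)-3,3',4',6-tetramethoxybiphenyl-2-carbaldehyde | COc1ccc(OC)c(-c2ccc(OC)c(OC)c2C(OC)OC)c1C=O
F6 | step 4 | lithium 4-phenylbut-1-en-2-olate | C=C(O[Li])CCc1ccccc1
F7 | step 4 | 1,1'-(3,3',4',6-tetramethoxybiphenyl-2,2'-diyl)bis(1-hydroxy-5-phenylpentan-3-one) | COc1ccc(OC)c(-c2ccc(OC)c(OC)c2C(O)CC(=O)CCc2ccccc2)c1C(O)CC(=O)CCc1ccccc1
F8 | step 4 | 1,1'-(3,3',4',6-tetramethoxybiphenyl-2,2'-diyl)bis(5-phenylpentane-1,3-dione) | COc1ccc(OC)c(-c2ccc(OC)c(OC)c2C(=O)CC(=O)CCc2ccccc2)c1C(=O)CC(=O)CCc1ccccc1
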